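The constants used here belong to no real substance, and the outcome is calculated.

The number to hold on to is 3.33 min, the holding time of target: one plus the partition ratio of target times the volume ratio, over the decay constant, which is the amount of target, both phases counted, held in balance per unit rate of making, since target decays in the first phase but shelters in the second.

    reagent in the reaction phase ⇌ reagent in the second phase, rate k1*([reagent in the reaction phase] - [reagent in the second phase]/K1) per volume of the first phase (K1 = 1.8, k1 = 0.12 s⁻¹)
    substrate + reagent in the reaction phase → target (k2 = 0.032 L mol⁻¹ s⁻¹)
    target ⇌ product in the second phase, rate k3*([target] - [product in the second phase]/K3) per volume of the first phase (K3 = 1.3, k3 = 0.022 s⁻¹)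
    target → decomposed product (k4 = 0.018 s⁻¹)
    reagent in the reaction phase + protic impurity → quenched reagent (k5 = 0.57 L mol⁻¹ s⁻¹)
    substrate + target → side product (k6 = 0.0041 L mol⁻¹ s⁻¹)
    2 reagent in the reaction phase → homo dimer (k7 = 0.15 L mol⁻¹ s⁻¹)

substrate 0.050 M; reagent in the second phase 1.20 equiv; protic impurity 2.50 mM; time 8.0 min; volume of the second phase over the first 2.0

- percent here means substrate units held: one side product counts as two
- what is said of target includes product in the second phase
- a doubled species enters its step squared and goes two at a time
- in the second phase: reagent in the second phase, product in the second phase; everything else is in the first
- charges count per volume of the first phase; a concentration in a rate is the amount of a species over the volume of its own phase; every rate counts per litre of the first phase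
- run time (flask): 8.0 min

- Tuesday's: doubling the amount of reagent in the second phase, all else as stated
- Wednesday's: doubling the transfer coefficient of step 1, all else as stated
- Sunday's: doubling the transfer coefficient of step 3, all else as stated

- target and product in the second phase together at 8.0 min, in percent of the substrate charged
- the change that raises the amount of target and product in the second phase together at 8.0 min, in percent of the substrate charged most ("none" if none brings more than 2 percentage points) (Tuesday's / Wednesday's / Sunday's / none)
- amount of target and product in the second phase together at 8.0 min, in percent of the substrate charged, after Wednesday's

We turn the constants into times, fastest first. Reagent crosses in about 8.33 s, so we let the reagent in the reaction phase ride at its partition with the second phase. Struck of the protic impurity, the charge then starts that level at 0.01250 M. Bare target has a half-life of 0.64 min and crosses in about 0.758 min. Next stands the holding time, and it is shorter than the run of 8.0 min, whereas coupling needs 7.2 min to halve the reagent. We therefore reckon target at balance at the asked time, a quasi-steady state with nothing crossing net, so our sum holds no transfer coefficient; this is our assumption for that moment, not for the climb before it. Loss to side product, at 56 min, is slower than the run.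

The yield is then the coupling constant times reagent level times holding time times the substrate fraction left. Dimerisation, drawing on the reserve, brings the level to 0.008984 M, and the mean level leaves 84.8 % of the substrate. Our figure is 4.88 %, for the flask and for Wednesday's alike. Tuesday's starts at 0.02554 M, ends at 0.01419 M and gains 1.8 percentage points, just under the margin of 2 points, yet it is the one change that enters the product.

The forecast says 4.3 % (3.9 % to 4.7 %), below our figure, then Tuesday's, and 4.4 % (4 % to 4.8 %) after Wednesday's, holding that “phase transfer is not limiting for the reagent”.

The simulation gives 4.28 %. Tuesday's wins with 2.6 points, against 0.23 points for Sunday's and 0.018 points for Wednesday's, which ends at 4.30 %.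

The loss of target to decomposed product takes 9.3 points in this flask: with that loss struck from the scheme, the yield is 13.6 % instead of 4.28 %. Target in this flask has climbed from 3.68 % at 4.00 min, and at 8.00 min reaction-phase target is made at 0.979 of the rate at which it is used up, close to balance. With the flask's readings at the asked time, 0.00785 M of reagent in the reaction phase and 86.0 % of substrate left, the same product gives 4.32 %. The neighbour flask at 0.20 M of substrate, with 0.0145 M and 67.0 %, gets 6.23 % from that product and actually holds 8.48 %.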